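The runs are simulated for substances that don't exist, noise included.

By 8.00 min Thursday's flask has lost 22.9% of its substrate, more than the 7.7% of the charge that stands as target, so I keep a ledger of the substrate, the limiting reagent, counted as parts of the charge.

the same everywhere: substrate 1.5 M; gas phase 170 mM (held)
- Thursday's: protic impurity 0.075 M; the very flask that is asked about, followed so far
- Sunday's: protic impurity 0.11 M; run made earlier
- flask: protic impurity 0.0750 M; time 20 min

| run | time / min | target / % | substrate / % |
|---|---|---|---|
| Thursday's | 0.667 | 0.2 | 98.7 |
| Thursday's | 1.00 | 1.1 | 97.3 |
| Thursday's | 2.00 | 4.0 | 94.5 |
| Thursday's | 3.00 | 5.4 | 91.9 |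
| Thursday's | 5.00 | 6.6 | 86.5 |
| Thursday's | 8.00 | 7.7 | 77.1 |
| Sunday's | 0.500 | 1.2 | 99.9 |
| Sunday's | 1.50 | 3.3 | 96.2 |
| Sunday's | 3.00 | 5.4 | 91.5 |
| Sunday's | 4.00 | 6.4 | 89.5 |
| Sunday's | 6.00 | 8.0 | 82.7 |
| Sunday's | 8.00 | 8.4 | 78.8 |

(scatter of a reading: 0.5 percentage points)

- at the start none of the gas phase is in solution

- amber: doubling the saturation concentration of gas phase, all else as stated
- green: doubling the transfer coefficient of the gas phase, all else as stated

- target at 20 min, in percent of the substrate charged
- the change that raises the amount of target at 20 min, in percent of the substrate charged most ("none" if none brings more than 2 percentage points) (amber / green / none)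
- amount of target at 20 min, in percent of the substrate charged, after green

At that reading Thursday's ledger has three entries: 77.1% still substrate, 7.7% target, and 15.2% gone where the readings don't show. A total says little about what comes next, so I divide one rate by another and time drops out. The margin is the target gained per substrate lost between two readings (the field's instantaneous selectivity). Thursday's last two readings give 0.117, but the pair from 2.00 min to 3.00 min gave 0.538, so the margin is shrinking. With a scatter of 0.5 percentage points on each reading these are rough figures, but Sunday's flask, with more protic impurity, reads 0.103 over its last two readings.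

Thursday's substrate falls by 0.0290 /min between 2.00 min and 8.00 min. The readings stop there, so it is only a straight-line guess that this pace holds to 20 min; on that guess a further 34.8% of the charge leaves the ledger. If the margin slides evenly to zero over that stretch, target collects half of the margin on it and ends near 9.74%, which is my figure. A gain of 2 points at this margin takes 17 points more substrate lost, and the margin is falling, so I pick none and put green near my figure too.

The forecast gives 9%, none and 9.3% after green (“a plateau or slow creep to about 9% at 20 min”), which is less than my figure.

The flask gives 7.32%, less than my figure. The best change is none: green adds 0.21 points and amber 0.06 points, both less than 2 points, and green ends at 7.54%.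

    dissolved gas + target → over-reacted product (k = 0.0333 /M/s)
    dissolved gas + protic impurity → quenched reagent (k = 0.00417 /M/s)
    substrate + target → side product (k = 0.00151 /M/s)
    gas phase ⇌ dissolved gas, rate k4*(csat - [dissolved gas]) (kL = 0.00568 /s)
    substrate + dissolved gas ⇌ target (K = 2.71 /M, k = 0.0386 /M/s)

The margin I read as 0.117 does not stop at zero. From 10.0 min to 20.0 min the flask's target goes from 8.28% to 7.32% while its substrate goes from 72.3% to 51.0%, a margin of −0.0449. The same flask read at 80 min continues the ledger: from 51.0% substrate falls to 2.40%, a margin of −0.135, and target stands at 0.755%.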